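**Retrosynthetic overview**
- Numbering: chromone O1–C8a (benzo ring A, pyranone ring B), isochromanone C1′–C8a′ (benzo ring C, lactone ring D), bridge CH2 = C9. The strategy rests on ring C (C4a′, C5′, C6′, C7′, C8′, C8a′), which carries six substituents and shares C4a′–C8a′ with ring D, so three alkynes, two of them tied through the C1′ ester, can supply all six carbons.
- End game: MOM off O5, silicon-to-oxygen exchange at C8′ (Tamao–Fleming) together with O6′ desilylation.
- Key disconnection: C4a′–C8a′, C5′–C6′ and C7′–C8′ lead back to diyne ester 16 and siloxypropyne 20; rings C and D form together and last.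
- Diyne 16 is cut at the C1′–O2′ ester (silylpropiolic acid 15 plus alcohol 11) and at the C9–alkyne bond (benzyl bromide 8 plus (R)-pent-4-yn-2-ol 10, C3′ from (R)-propylene oxide).
- Rings A and B are made first from 2,4,6-trihydroxyacetophenone (ring B closed in step 1); C9 is put on C6 by phenoxide-directed formylation.

Key step: step 12

Remark on the chemistry: the chelated 5-OH is the only free phenol of 4, so a phenoxide-directed reaction is assumed to address C6 and not C8. Siloxypropyne 20 is made from propyne by acetylide oxidation, the direct access to a methyl-substituted ynolate.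

**Route**

Step 1
Reactants: 1 2,4,6-trihydroxyacetophenone
Product: 3 5,7-dihydroxy-2-methyl-4H-chromen-4-one (noreugenin), via 3-acetyl-5,7-diacetoxy-2-methylchromone 2 (not isolated)
Conditions: Ac2O, NaOAc, 180 °C; then aq Na2CO3, reflux; AcOH to pH 5
Reagents that add atoms: acetic anhydride, CC(=O)OC(C)=O
Why: Kostanecki–Robinson acylation and cyclodehydration should build the 2-methylpyranone ring, and aqueous carbonate should then remove the two O-acetyl groups and the 3-acetyl group (retro-Claisen deacylation).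

Step 2
Reactants: 3 noreugenin
Product: 4 5-hydroxy-7-methoxy-2-methyl-4H-chromen-4-one (eugenin)
Conditions: MeI (1.05 equiv), K2CO3 (1.1 equiv), acetone, reflux
Reagents that add atoms: iodomethane, CI
Why: Williamson O-methylation should occur at O7 only, because the 5-OH is hydrogen-bonded to C4=O and is much less acidic and nucleophilic.

Step 3
Reactants: 4 eugenin
Product: 5 5-hydroxy-7-methoxy-2-methyl-4-oxo-4H-chromene-6-carbaldehyde
Conditions: MgCl2, Et3N, (CH2O)n, MeCN, reflux; then 1 M HCl
Reagents that add atoms: formaldehyde (as paraformaldehyde), C=O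
Why: In the Casnati–Skattebøl ortho-formylation the magnesium phenoxide of O5 should deliver formaldehyde through a six-membered chelate to the only free ortho carbon, C6, and a second formaldehyde should oxidise the benzylic alkoxide by hydride transfer, so C8 stays untouched.

Step 4
Reactants: 5 6-formyl chromone
Product: 6 7-methoxy-5-(methoxymethoxy)-2-methyl-4-oxo-4H-chromene-6-carbaldehyde
Conditions: MOMCl, i-Pr2NEt, n-Bu4NI (cat.), CH2Cl2, 0 → 40 °C
Reagents that add atoms: chloromethyl methyl ether, COCCl
Why: O-alkylation of the acidic, doubly chelated phenol by the very reactive chloromethyl ether should give the MOM ether, which is needed because a free ortho-hydroxybenzyl halide would collapse to an ortho-quinone methide.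

Step 5
Reactants: 6 MOM-protected aldehyde
Product: 7 6-(hydroxymethyl)-7-methoxy-5-(methoxymethoxy)-2-methyl-4H-chromen-4-one
Conditions: NaBH4, THF/MeOH, −20 °C
Reagents that add atoms: none
Why: Chemoselective borohydride reduction should take the aryl aldehyde far faster than the vinylogous ester carbonyl of the chromone at low temperature.

Step 6
Reactants: 7 benzylic alcohol
Product: 8 6-(bromomethyl)-7-methoxy-5-(methoxymethoxy)-2-methyl-4H-chromen-4-one
Conditions: CBr4, PPh3, CH2Cl2, 0 °C; used at once
Reagents that add atoms: carbon tetrabromide, BrC(Br)(Br)Br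
Why: Appel bromination runs under neutral conditions that spare the MOM acetal, and the electron-rich benzylic bromide is carried on without storage.

Step 7
Reactants: 9 (R)-2-methyloxirane
Product: 10 (R)-pent-4-yn-2-ol
Conditions: LiC≡CH·H2NCH2CH2NH2, DMSO, 0 °C → rt; then H2O
Reagents that add atoms: lithium acetylide (as its ethylenediamine complex), [Li]C#C
Why: SN2 epoxide opening by acetylide at the unsubstituted CH2 leaves the stereocentre (the future C3′) untouched, so it stays (R).

Step 8
Reactants: 8 benzylic bromide; 10 (R)-pent-4-yn-2-ol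
Product: 11 6-[(5R)-5-hydroxyhex-2-yn-1-yl]-7-methoxy-5-(methoxymethoxy)-2-methyl-4H-chromen-4-one
Conditions: CuI (20 mol %), n-Bu4NI (20 mol %), K2CO3, MeCN, rt → 40 °C
Reagents that add atoms: none
Why: Copper-catalysed alkynylation of a benzylic halide (copper acetylide substitution) should form the C9–alkyne bond under carbonate conditions mild enough to leave the secondary alcohol unalkylated and to avoid propargyl-to-allene isomerisation.

Step 9
Reactants: 12 prop-2-ynoic acid
Product: 15 3-[benzyl(dimethyl)silyl]prop-2-ynoic acid, via dilithium propiolate 13 (not isolated), via bis-silyl propiolate 14 (not isolated)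
Conditions: n-BuLi (2.05 equiv), THF, −78 °C; BnMe2SiCl (2.2 equiv), −78 °C → rt; then 1 M HCl
Reagents that add atoms: benzylchlorodimethylsilane, C[Si](C)(Cl)Cc1ccccc1
Why: C-silylation of the acetylide carbon of the dianion should give the alkynylsilane, and the silyl ester formed alongside is hydrolysed in the acidic work-up while the C–Si bond stays.

Step 10
Reactants: 11 homopropargylic alcohol; 15 silylpropiolic acid
Product: 16 (2R)-6-[7-methoxy-5-(methoxymethoxy)-2-methyl-4-oxo-4H-chromen-6-yl]hex-4-yn-2-yl 3-[benzyl(dimethyl)silyl]prop-2-ynoate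
Conditions: DCC, DMAP (5 mol %), CH2Cl2, 0 °C → rt
Reagents that add atoms: none
Why: Steglich esterification acylates oxygen without breaking the carbinol C–O bond, so C3′ keeps its (R) configuration, and the 3-silyl group shields the ynoate from conjugate addition.

Step 11
Reactants: 17 prop-1-yne
Product: 20 triisopropyl(prop-1-yn-1-yloxy)silane, via prop-1-yn-1-yllithium 18 (not isolated), via lithium prop-1-yn-1-olate 19 (not isolated)
Conditions: n-BuLi, THF, −78 °C; t-BuOOLi (from t-BuOOH and LiN(SiMe3)2), −78 → 0 °C; i-Pr3SiOTf, −78 °C → rt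
Reagents that add atoms: tert-butyl hydroperoxide, CC(C)(C)OO; triisopropylsilyl trifluoromethanesulfonate, CC(C)[Si](OS(=O)(=O)C(F)(F)F)(C(C)C)C(C)C
Why: Julia-type oxidation of the lithium acetylide by lithium tert-butyl peroxide should give the ynolate, which the bulky silyl triflate traps on oxygen as the ynol ether.

Step 12
Reactants: 16 diyne ester; 20 siloxypropyne
Product: 21 (3R)-8-[benzyl(dimethyl)silyl]-5-{[7-methoxy-5-(methoxymethoxy)-2-methyl-4-oxo-4H-chromen-6-yl]methyl}-3,7-dimethyl-6-[(triisopropylsilyl)oxy]isochroman-1-one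
Conditions: [Rh(cod)2]BF4 (10 mol %), rac-BINAP (10 mol %), H2 then Ar (removal of cod), CH2Cl2, rt; slow addition of 16 to 20 (3 equiv)
Reagents that add atoms: none
Why: Proposed new method: the cationic monovalent rhodium–bisphosphine fragment should either cyclise the two tethered alkynes of 16 oxidatively to a trivalent rhodacyclopentadiene (C4a′–C8a′ formed) or first couple the electron-poor ynoate with the electron-rich ynol ether (C7′–C8′ formed), and insertion of the third alkyne followed by reductive elimination releases the same benzene by either path. The closest known reactions are the cationic rhodium–bisphosphine [2+2+2] cycloadditions of ester-tethered 1,6- and 1,7-diynes with monoalkynes and the cross-cyclotrimerisations of alkynoates with heteroatom-substituted electron-rich alkynes; a siloxyalkyne at this level of substitution has not been used. Ring D, the six-membered lactone, closes by annulation through the existing C1′ ester tether when C4a′–C8a′ forms, and ring C closes as the all-carbon six-membered ring of the [2+2+2] event when C5′–C6′ and C7′–C8′ form. No stereocentre is created, and C3′ (R) from 10 lies outside the reacting atoms. The step needs one orientation of the ynol ether: its nucleophilic methyl-bearing carbon should bond to C8′, the electrophilic β-carbon of the silyl ynoate, and its siloxy carbon to C5′, a polarity-matched pairing that also keeps the triisopropylsilyloxy group away from the benzyldimethylsilyl group. Cross-trimerisation over homo-trimerisation is favoured by the tether, by slow addition of 16 to excess 20, and by near-neutral conditions at room temperature that the acid-sensitive ynol ether should tolerate.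

Step 13
Reactants: 21 cycloadduct
Product: 23 (3R)-6,8-dihydroxy-5-{[7-methoxy-5-(methoxymethoxy)-2-methyl-4-oxo-4H-chromen-6-yl]methyl}-3,7-dimethylisochroman-1-one, via arylsilanol 22 (not isolated)
Conditions: n-Bu4NF (3.5 equiv), THF, 0 °C → rt; then KHCO3, 30% H2O2, MeOH, 40 °C
Reagents that add atoms: hydrogen peroxide, OO
Why: In this Tamao–Fleming oxidation fluoride should cleave the benzyl–silicon bond to the arylsilanol and the O6′ silyl ether, after which hydroperoxide attacks silicon and the C8′ aryl group migrates to oxygen, the bicarbonate buffer sparing lactone and chromone.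

Step 14
Reactants: 23 MOM ether
Product: 24 (3R)-6,8-dihydroxy-5-[(5-hydroxy-7-methoxy-2-methyl-4-oxo-4H-chromen-6-yl)methyl]-3,7-dimethylisochroman-1-one (CNP0180307.1)
Conditions: HCl (2 M in MeOH), THF/MeOH, rt
Reagents that add atoms: none
Why: Acid-catalysed acetal cleavage should free the chelated 5-OH, methanol trapping the methoxymethyl cation as dimethoxymethane so that no formaldehyde remains to attack the electron-rich rings, while lactone and chromone are stable to dilute methanolic acid.

**Compound list**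
1 | 2,4,6-trihydroxyacetophenone | CC(=O)c1c(O)cc(O)cc1O | starting material
2 | 3-acetyl-2-methyl-4-oxo-4H-chromene-5,7-diyl diacetate | CC(=O)Oc1cc(OC(C)=O)c2c(c1)oc(C)c(C(C)=O)c2=O | intermediate
3 | 5,7-dihydroxy-2-methyl-4H-chromen-4-one | Cc1cc(=O)c2c(O)cc(O)cc2o1 | intermediate
4 | 5-hydroxy-7-methoxy-2-methyl-4H-chromen-4-one | COc1cc(O)c2c(c1)oc(C)cc2=O | intermediate
5 | 5-hydroxy-7-methoxy-2-methyl-4-oxo-4H-chromene-6-carbaldehyde | COc1cc2oc(C)cc(=O)c2c(O)c1C=O | intermediate
6 | 7-methoxy-5-(methoxymethoxy)-2-methyl-4-oxo-4H-chromene-6-carbaldehyde | COCOc1c(C=O)c(OC)cc2oc(C)cc(=O)c12 | intermediate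
7 | 6-(hydroxymethyl)-7-methoxy-5-(methoxymethoxy)-2-methyl-4H-chromen-4-one | COCOc1c(CO)c(OC)cc2oc(C)cc(=O)c12 | intermediate
8 | 6-(bromomethyl)-7-methoxy-5-(methoxymethoxy)-2-methyl-4H-chromen-4-one | COCOc1c(CBr)c(OC)cc2oc(C)cc(=O)c12 | intermediate
9 | (R)-2-methyloxirane | C[C@@H]1CO1 | starting material
10 | (R)-pent-4-yn-2-ol | C[C@@H](O)CC#C | intermediate
11 | 6-[(5R)-5-hydroxyhex-2-yn-1-yl]-7-methoxy-5-(methoxymethoxy)-2-methyl-4H-chromen-4-one | C[C@@H](O)CC#CCc1c(OC)cc2oc(C)cc(=O)c2c1OCOC | intermediate
12 | prop-2-ynoic acid | C#CC(=O)O | starting material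
13 | dilithium propiolate (lithium 3-lithioprop-2-ynoate) | [Li]C#CC(=O)O[Li] | intermediate
14 | benzyl(dimethyl)silyl 3-[benzyl(dimethyl)silyl]prop-2-ynoate | C[Si](C)(Cc1ccccc1)C#CC(=O)O[Si](C)(C)Cc1ccccc1 | intermediate
15 | 3-[benzyl(dimethyl)silyl]prop-2-ynoic acid | C[Si](C)(Cc1ccccc1)C#CC(=O)O | intermediate
16 | (2R)-6-[7-methoxy-5-(methoxymethoxy)-2-methyl-4-oxo-4H-chromen-6-yl]hex-4-yn-2-yl 3-[benzyl(dimethyl)silyl]prop-2-ynoate | C[C@H](CC#CCc1c(OC)cc2oc(C)cc(=O)c2c1OCOC)OC(=O)C#C[Si](C)(C)Cc1ccccc1 | intermediate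
17 | prop-1-yne | CC#C | starting material
18 | prop-1-yn-1-yllithium | CC#C[Li] | intermediate
19 | lithium prop-1-yn-1-olate | CC#CO[Li] | intermediate
20 | triisopropyl(prop-1-yn-1-yloxy)silane | CC#CO[Si](C(C)C)(C(C)C)C(C)C | intermediate
21 | (3R)-8-[benzyl(dimethyl)silyl]-5-{[7-methoxy-5-(methoxymethoxy)-2-methyl-4-oxo-4H-chromen-6-yl]methyl}-3,7-dimethyl-6-[(triisopropylsilyl)oxy]isochroman-1-one | C[C@@H]1Cc2c(Cc3c(OC)cc4oc(C)cc(=O)c4c3OCOC)c(O[Si](C(C)C)(C(C)C)C(C)C)c(C)c([Si](C)(C)Cc3ccccc3)c2C(=O)O1 | intermediate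
22 | (3R)-6-hydroxy-8-[hydroxy(dimethyl)silyl]-5-{[7-methoxy-5-(methoxymethoxy)-2-methyl-4-oxo-4H-chromen-6-yl]methyl}-3,7-dimethylisochroman-1-one | C[C@@H]1Cc2c(Cc3c(OC)cc4oc(C)cc(=O)c4c3OCOC)c(O)c(C)c([Si](C)(C)O)c2C(=O)O1 | intermediate
23 | (3R)-6,8-dihydroxy-5-{[7-methoxy-5-(methoxymethoxy)-2-methyl-4-oxo-4H-chromen-6-yl]methyl}-3,7-dimethylisochroman-1-one | C[C@@H]1Cc2c(Cc3c(OC)cc4oc(C)cc(=O)c4c3OCOC)c(O)c(C)c(O)c2C(=O)O1 | intermediate
24 | (3R)-6,8-dihydroxy-5-[(5-hydroxy-7-methoxy-2-methyl-4-oxo-4H-chromen-6-yl)methyl]-3,7-dimethylisochroman-1-one | COc1cc2oc(C)cc(=O)c2c(O)c1Cc1c(O)c(C)c(O)c2c1C[C@@H](C)OC2=O | target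

**Step count**
Total: 14 steps. Longest linear sequence: 11 steps (1–6, 8, 10, 12, 13, 14).

**Steps most likely to fail**

Step 12. The ynol ether may decompose or oligomerise at the cationic rhodium centre, the ester may stay in its extended conformation so that the two tethered alkynes never cyclise, or the ynol ether may insert in the reverse orientation. The fallback uses known chemistry, sets out from aldehyde 5 (with epoxide 9) and comes back at target 24; it joins a preformed ring C/D unit to the chromone by Friedel–Crafts benzylation. Commercial 2,4-dimethoxy-3-methylbenzoic acid is converted ((COCl)2, then Et2NH) into N,N-diethyl-2,4-dimethoxy-3-methylbenzamide F1. Amide-directed ortho-lithiation (s-BuLi, TMEDA, THF, −78 °C) and opening of 9 in the presence of BF3·OEt2 should give N,N-diethyl-6-[(2R)-2-hydroxypropyl]-2,4-dimethoxy-3-methylbenzamide F2. Acid lactonisation (TsOH, toluene, reflux) should give (3R)-6,8-dimethoxy-3,7-dimethylisochroman-1-one F3, and BBr3 (CH2Cl2, −78 °C → rt) the diphenol (3R)-6,8-dihydroxy-3,7-dimethylisochroman-1-one F4. Aldehyde 5 is reduced (NaBH4, THF/MeOH, −20 °C) to 5-hydroxy-6-(hydroxymethyl)-7-methoxy-2-methyl-4H-chromen-4-one F5. Acid-promoted ionisation of F5 to the ortho-quinone methide (TsOH cat., dioxane, 60 °C) in the presence of excess F4 should benzylate C5′, the only free position of ring C, and give 24 directly.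

Step 13. Fluoride may cleave the aryl–silicon bond (protodesilylation assisted by the ortho lactone carbonyl) in competition with the benzyl–silicon bond, or aryl migration may stall at the hindered silanol. The fallback sets out from 12 and 11 and comes back at 24; it carries the C8′ silicon as an allylsilane that is unmasked by acid instead of by fluoride attack. Dianion 13 is quenched with allylchlorodimethylsilane to give, through the silyl ester allyl(dimethyl)silyl 3-[allyl(dimethyl)silyl]prop-2-ynoate F6 (hydrolysed in the work-up), 3-[allyl(dimethyl)silyl]prop-2-ynoic acid F7. Esterification with 11 (DCC, DMAP) should give (2R)-6-[7-methoxy-5-(methoxymethoxy)-2-methyl-4-oxo-4H-chromen-6-yl]hex-4-yn-2-yl 3-[allyl(dimethyl)silyl]prop-2-ynoate F8. The cycloaddition of step 12 with 20 should give (3R)-8-[allyl(dimethyl)silyl]-5-{[7-methoxy-5-(methoxymethoxy)-2-methyl-4-oxo-4H-chromen-6-yl]methyl}-3,7-dimethyl-6-[(triisopropylsilyl)oxy]isochroman-1-one F9. KHF2 and CF3CO2H in CH2Cl2 should remove the allyl group by protodesilylation, and the MOM ether with it, to give (3R)-8-[fluoro(dimethyl)silyl]-5-[(5-hydroxy-7-methoxy-2-methyl-4-oxo-4H-chromen-6-yl)methyl]-3,7-dimethyl-6-[(triisopropylsilyl)oxy]isochroman-1-one F10. KF, KHCO3 and H2O2 in THF/MeOH at 40 °C should then oxidise F10 at C8′, the fluoride cleaving the O6′ silyl ether in the same flask, to give 24.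

Step 3. Magnesium may stay locked in the O5/O4 chelate so that formaldehyde is not delivered to C6 and 4 is recovered, or the amine base may hydroxymethylate the acidic 2-methyl group. The fallback sets out from 4 and comes back at 7; it replaces formylation by halogenation and cross-coupling. Iodination ortho to the chelated phenol (BnMe3N·ICl2, CaCO3, CH2Cl2/MeOH, rt) should give 5-hydroxy-6-iodo-7-methoxy-2-methyl-4H-chromen-4-one F11. MOM protection (MOMCl, i-Pr2NEt) gives 6-iodo-7-methoxy-5-(methoxymethoxy)-2-methyl-4H-chromen-4-one F12, and Stille hydroxymethylation with Bu3SnCH2OH (Pd(PPh3)4, dioxane, 100 °C) should give 7.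

**Further compounds**
F1 | step 12 | N,N-diethyl-2,4-dimethoxy-3-methylbenzamide | CCN(CC)C(=O)c1ccc(OC)c(C)c1OC
F2 | step 12 | N,N-diethyl-6-[(2R)-2-hydroxypropyl]-2,4-dimethoxy-3-methylbenzamide | CCN(CC)C(=O)c1c(C[C@@H](C)O)cc(OC)c(C)c1OC
F3 | step 12 | (3R)-6,8-dimethoxy-3,7-dimethylisochroman-1-one | COc1cc2C[C@@H](C)OC(=O)c2c(OC)c1C
F4 | step 12 | (3R)-6,8-dihydroxy-3,7-dimethylisochroman-1-one | Cc1c(O)cc2C[C@@H](C)OC(=O)c2c1O
F5 | step 12 | 5-hydroxy-6-(hydroxymethyl)-7-methoxy-2-methyl-4H-chromen-4-one | COc1cc2oc(C)cc(=O)c2c(O)c1CO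
F6 | step 13 | allyl(dimethyl)silyl 3-[allyl(dimethyl)silyl]prop-2-ynoate | C=CC[Si](C)(C)C#CC(=O)O[Si](C)(C)CC=C
F7 | step 13 | 3-[allyl(dimethyl)silyl]prop-2-ynoic acid | C=CC[Si](C)(C)C#CC(=O)O
F8 | step 13 | (2R)-6-[7-methoxy-5-(methoxymethoxy)-2-methyl-4-oxo-4H-chromen-6-yl]hex-4-yn-2-yl 3-[allyl(dimethyl)silyl]prop-2-ynoate | C[C@H](CC#CCc1c(OC)cc2oc(C)cc(=O)c2c1OCOC)OC(=O)C#C[Si](C)(C)CC=C
F9 | step 13 | (3R)-8-[allyl(dimethyl)silyl]-5-{[7-methoxy-5-(methoxymethoxy)-2-methyl-4-oxo-4H-chromen-6-yl]methyl}-3,7-dimethyl-6-[(triisopropylsilyl)oxy]isochroman-1-one | C[C@@H]1Cc2c(Cc3c(OC)cc4oc(C)cc(=O)c4c3OCOC)c(O[Si](C(C)C)(C(C)C)C(C)C)c(C)c([Si](C)(C)CC=C)c2C(=O)O1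
F10 | step 13 | (3R)-8-[fluoro(dimethyl)silyl]-5-[(5-hydroxy-7-methoxy-2-methyl-4-oxo-4H-chromen-6-yl)methyl]-3,7-dimethyl-6-[(triisopropylsilyl)oxy]isochroman-1-one | C[C@@H]1Cc2c(Cc3c(OC)cc4oc(C)cc(=O)c4c3O)c(O[Si](C(C)C)(C(C)C)C(C)C)c(C)c([Si](C)(C)F)c2C(=O)O1
F11 | step 3 | 5-hydroxy-6-iodo-7-methoxy-2-methyl-4H-chromen-4-one | COc1cc2oc(C)cc(=O)c2c(O)c1I
F12 | step 3 | 6-iodo-7-methoxy-5-(methoxymethoxy)-2-methyl-4H-chromen-4-one | COCOc1c(I)c(OC)cc2oc(C)cc(=O)c12
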